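Amounts opened the meeting: 0.20 M of L against 0.210 M of J, which makes L the limiting reagent, and the flasks were read out as follows.

| flask | L | J | temperature | time | remark |
|---|---|---|---|---|---|
| larch | 0.20 M (fed, over 12 min) | 0.210 M | 40 °C | 30 min | all else is in the flask from the start; the feed brings no volume worth counting |
| oak | 0.20 M | 0.210 M | 40 °C | 30 min | everything together at the start |
| cedar | 0.20 M | 0.210 M (fed, over 12 min) |  | 30 min | the addition at 0 °C, then warmed to 40 °C; the feed brings no volume worth counting |
| elm | 0.20 M | 0.210 M (fed, over 12 min) | 40 °C | 30 min | all else is in the flask from the start; the feed brings no volume worth counting |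

    L + J + L.J → 2 L.J (k1 = 5.66 M⁻² min⁻¹, Ea1 = 37.0 kJ mol⁻¹)
    L + J → L.J (k2 = 0.00998 M⁻¹ min⁻¹, Ea2 = 65.0 kJ mol⁻¹)
    D ⇌ L.J, rate k3*(cs3 - [L.J]) while solid is left; crystals form when [L.J] > cs3 (cs3 = 0.11 M, k3 = 2.37 min⁻¹)
    J → X (k4 = 2.25 × 10⁻⁵ min⁻¹, Ea4 = 107 kJ mol⁻¹)
    L.J → Q (k5 = 0.0346 min⁻¹, Ea5 = 99.0 kJ mol⁻¹)
    (constants at 40 °C)

- L.J is meant together with its D
- solid, in amounts per volume of the solution: D
- the constants hold at 40 °C; other temperatures follow from the activation energies

1. the best flask by amount of L.J, in percent of the L charged; "all alike" if 1.5 percentage points covers them all (larch / oak / cedar / elm / all alike)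
2. amount of L.J at the end, in percent of the L charged, larch
3. amount of L.J at the end, in percent of the L charged, oak
4. amount of L.J at the end, in percent of the L charged, cedar
5. amount of L.J at the end, in percent of the L charged, elm

I argued that the concentration to find is the one that sets the order of the rate. The two forming steps together run at [L][J] times the uncatalysed constant plus the catalysed constant times [L.J]. The rate therefore turns from zero order to first order in [L.J] once [L.J] passes the ratio of those constants, 0.00176 M, which is 0.880% of the L charged.

Past that point, I said, L.J grows pseudo-first-order. On the full charge its catalysed gain per L.J, less its loss to Q, is 0.203 min⁻¹. I named this, taken at the [L] and [J] of the moment, the net growth constant. On the full charge that reckons to a doubling time of 3.41 min for L.J, with gain above loss.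

I then summed that constant over the time with the charge held. Oak gets 6.09. Larch and elm get 4.67 each, a steady feed of either reagent giving [L][J] on average half its full value during the feed. Cedar, counted from the warming with the cold addition left out, gets 3.66. My order was oak, then larch with elm, then cedar.

The chair objected that the seed, 0.00206 M, raised by the oak sum comes to 0.914 M, which is more than the L charged. I conceded that the curve must bend, and I committed to the order and to no percentages.

The forecast's maker named oak as best, with larch 33%, oak 42%, cedar 22% and elm 33%, on the ground that “the yield depends on how early both reagents are fully present”. The order matched mine; the percentages were the forecast's own.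

The simulation gives oak as best, with larch 32.3%, oak 39.1%, cedar 21.1% and elm 32.3%, the order of the sums. At 30.0 min cedar holds L at 74.5% and J at 75.7%, which puts its net growth constant at 0.0995 min⁻¹, against 0.203 min⁻¹ on the charge. The neighbour of cedar with 0.12 M of L has a net growth constant of 0.108 min⁻¹ on its full charge. Over the warm time that sums to 1.94, and with its own seed the reckoned exponential comes to 11.6% of its L. That neighbour ends with 9.79% of L.J and 87.9% of its L still there.

The numbers belong to no real substance, and the outcome is calculated.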